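**Retrosynthetic overview**

1. Target 20 comes from diol 18 by C2-selective acetylation and tert-butyl ester cleavage; the C7=C8 olefin of 18 comes from radical removal of an allylic phenylthio group at C8 (17 → 18).
2. Ring A is closed last, onto a finished ring B, in one flask (15 → 17): C4–C5 by Claisen rearrangement of the C7–O enol ether of 2-methylmalonaldehyde, then C2–C3 by SmI2 pinacol coupling of the C2 aldehyde (arm on C10) with one of the two new formyl groups.
3. Enabling feature: in ring A the glycol carbons C2/C3 and the formyl-bearing quaternary C4 are a masked 2-methylmalonaldehyde (C3 and C19 are its two formyl carbons), and C4 is bonded to C5, the far end of the C5=C6–C7–O allyl unit of ring B, so an oxygen on C7 can deliver C4 to the correct face of C5.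
4. Ring B (enone 7) comes from a Diels–Alder reaction of an amino-siloxy diene with the (E)-enal 4 made from (R)-citronellic acid (C13 from the pool, C9/C10 from the cycloaddition); the C8 substituents and the C7 carbinol follow by enolate chemistry and Luche reduction.
5. Ring order: ring B (step 3), then ring A (step 10).

Key step: step 10

Numbering and faces: labdane numbering of the target is used for all compounds (ring A: C1–C5 and C10; ring B: C5–C10; side chain C11–C16 with C15 the carboxyl carbon; C17 methyl on C8; C18 methyl and C19 formyl on C4; C20 methyl on C10). "Upper face" is the face that carries C20.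

Assumption: the TADDOL catalyst in step 3 is taken to discriminate the enal faces as it does for 2-substituted acroleins; the enantiomer that leads to 7 is written as (R,R) and would be exchanged for its mirror image if the sense is opposite.

**Route**

Step 1
Reactants: 1 (R)-citronellic acid
Product: 2 tert-butyl (3R)-3,7-dimethyloct-6-enoate
Conditions: tert-butyl 2,2,2-trichloroacetimidate, cyclohexane/CH2Cl2, rt
Reagents that add atoms: tert-butyl 2,2,2-trichloroacetimidate CC(C)(C)OC(=N)C(Cl)(Cl)Cl
Why: O-alkylation of the carboxylic acid by the acid-activated trichloroacetimidate (tert-butyl ester formation) needs no strong acid, so the trisubstituted olefin and the C13 stereocentre are not touched.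

Step 2
Reactants: 2 tert-butyl (3R)-3,7-dimethyloct-6-enoate
Product: 4 tert-butyl (3R,6E)-3,7-dimethyl-8-oxooct-6-enoate, via allylic alcohol 3 (not isolated)
Conditions: SeO2 (cat.), t-BuOOH, salicylic acid (cat.), CH2Cl2, rt; then MnO2, CH2Cl2, rt
Reagents that add atoms: tert-butyl hydroperoxide CC(C)(C)OO
Why: SeO2 allylic oxidation (ene reaction then [2,3]-shift) is selective for the (E)-methyl group of a trisubstituted olefin, and MnO2 completes the allylic oxidation to the (E)-enal.

Step 3
Reactants: 4 tert-butyl (3R,6E)-3,7-dimethyl-8-oxooct-6-enoate; 5 (E)-1-(dimethylamino)-3-(tert-butyldimethylsilyloxy)buta-1,3-diene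
Product: 7 tert-butyl (3R)-5-(2-formyl-2-methyl-5-oxocyclohex-3-en-1-yl)-3-methylpentanoate (C10 methyl and C9 side chain both on the upper face), via cycloadduct 6 (not isolated)
Conditions: (R,R)-1-naphthyl-TADDOL (20 mol %), toluene, −40 °C → rt; then HF (aq), MeCN, 0 °C
Reagents that add atoms: none
Why: Diels–Alder reaction under hydrogen-bond catalysis joins the nucleophilic diene terminus to the enal β-carbon (C9) and the amino-bearing terminus to the α-carbon (C10), the (E)-geometry of 4 places the C10 methyl cis to the C9 side chain, the catalyst sets the absolute configuration of both centres, and HF then unveils the enone by desilylation and loss of dimethylamine.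

Step 4
Reactants: 7 tert-butyl (3R)-5-(2-formyl-2-methyl-5-oxocyclohex-3-en-1-yl)-3-methylpentanoate
Product: 9 tert-butyl (3R)-5-[2-(2,2-dimethoxyethyl)-2-methyl-5-oxocyclohex-3-en-1-yl]-3-methylpentanoate, via enol ether 8 (not isolated)
Conditions: (methoxymethyl)triphenylphosphonium chloride, KN(SiMe3)2, THF, −78 → 0 °C; then MeOH, pyridinium p-toluenesulfonate (cat.), rt
Reagents that add atoms: (methoxymethyl)triphenylphosphonium chloride COC[P+](c1ccccc1)(c1ccccc1)c1ccccc1.[Cl-]; methanol CO
Why: Wittig olefination with the methoxymethylidene ylide should be faster at the aldehyde than at the conjugated ketone, and acid-catalysed addition of methanol to the enol ether stores the homologated aldehyde carbon (C2) as its dimethyl acetal.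

Step 5
Reactants: 9 tert-butyl (3R)-5-[2-(2,2-dimethoxyethyl)-2-methyl-5-oxocyclohex-3-en-1-yl]-3-methylpentanoate
Product: 10 tert-butyl (3R)-5-[2-(2,2-dimethoxyethyl)-2-methyl-5-oxo-6-(phenylsulfanyl)cyclohex-3-en-1-yl]-3-methylpentanoate (PhS on the lower face)
Conditions: LiN(i-Pr)2, THF, −78 °C; then PhSSO2Ph, −78 → 0 °C
Reagents that add atoms: S-phenyl benzenethiosulfonate O=S(=O)(Sc1ccccc1)c1ccccc1
Why: Kinetic α′-deprotonation of the enone (the γ-position C10 is quaternary) and sulfenylation of the cross-conjugated enolate at C8, anti to the C9 side chain.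

Step 6
Reactants: 10 tert-butyl (3R)-5-[2-(2,2-dimethoxyethyl)-2-methyl-5-oxo-6-(phenylsulfanyl)cyclohex-3-en-1-yl]-3-methylpentanoate
Product: 11 tert-butyl (3R)-5-[2-(2,2-dimethoxyethyl)-2,6-dimethyl-5-oxo-6-(phenylsulfanyl)cyclohex-3-en-1-yl]-3-methylpentanoate (C17 methyl on the lower face and PhS on the upper face)
Conditions: NaH, THF, 0 °C; then MeI, 0 °C → rt
Reagents that add atoms: iodomethane CI
Why: C-alkylation of the sulfur-stabilised enolate with MeI from the face anti to the C9 side chain, which leaves the phenylthio group on the upper face.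

Step 7
Reactants: 11 tert-butyl (3R)-5-[2-(2,2-dimethoxyethyl)-2,6-dimethyl-5-oxo-6-(phenylsulfanyl)cyclohex-3-en-1-yl]-3-methylpentanoate
Product: 12 tert-butyl (3R)-5-[2-(2,2-dimethoxyethyl)-5-hydroxy-2,6-dimethyl-6-(phenylsulfanyl)cyclohex-3-en-1-yl]-3-methylpentanoate (C7 hydroxyl on the upper face)
Conditions: NaBH4, CeCl3·7H2O, MeOH, −78 → −20 °C
Reagents that add atoms: none
Why: Luche 1,2-reduction, in which hydride should add anti to the adjacent axial C–S bond (lower face), so the C7 hydroxyl ends up on the upper face, cis to sulfur, the C9 side chain and C20.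

Step 8
Reactants: 12 tert-butyl (3R)-5-[2-(2,2-dimethoxyethyl)-5-hydroxy-2,6-dimethyl-6-(phenylsulfanyl)cyclohex-3-en-1-yl]-3-methylpentanoate
Product: 13 tert-butyl (3R)-5-[5-hydroxy-2,6-dimethyl-2-(2-oxoethyl)-6-(phenylsulfanyl)cyclohex-3-en-1-yl]-3-methylpentanoate
Conditions: pyridinium p-toluenesulfonate (cat.), acetone/H2O, 40 °C
Reagents that add atoms: water O
Why: Mild acid hydrolysis of the dimethyl acetal frees the C2 aldehyde, while the cis β-hydroxy sulfide cannot ionise through an episulfonium ion and the hydroxyl cannot reach the aldehyde on the opposite ring face.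

Step 9
Reactants: 13 tert-butyl (3R)-5-[5-hydroxy-2,6-dimethyl-2-(2-oxoethyl)-6-(phenylsulfanyl)cyclohex-3-en-1-yl]-3-methylpentanoate; 14 (E)-3-ethoxy-2-methylprop-2-enal
Product: 15 tert-butyl (3R)-5-[2,6-dimethyl-5-[(E)-2-methyl-3-oxoprop-1-enoxy]-2-(2-oxoethyl)-6-(phenylsulfanyl)cyclohex-3-en-1-yl]-3-methylpentanoate
Conditions: pyridinium p-toluenesulfonate (cat.), toluene, 60 °C, reduced pressure (ethanol removed)
Reagents that add atoms: none
Why: Acid-catalysed enol ether exchange (addition of the alcohol to the β-carbon of the vinylogous ester and loss of ethanol) gives the allyl enol ether of 2-methylmalonaldehyde without breaking the C7–O bond, so C7 keeps its configuration.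

Step 10
Reactants: 15 tert-butyl (3R)-5-[2,6-dimethyl-5-[(E)-2-methyl-3-oxoprop-1-enoxy]-2-(2-oxoethyl)-6-(phenylsulfanyl)cyclohex-3-en-1-yl]-3-methylpentanoate
Product: 17 tert-butyl 2,3-dihydroxy-19-oxo-8-(phenylsulfanyl)labd-6-en-15-oate (2-OH, 3-OH, C18, H5, H9 and C17 on the lower face; C19 formyl, C20, C9 side chain and PhS on the upper face; 13R), via trialdehyde 16 (not isolated)
Conditions: toluene, BHT (cat.), 160 °C (sealed tube); then −78 °C, SmI2 (2.2 equiv, THF), t-BuOH (2 equiv), −78 → −20 °C; aq. NH4Cl
Reagents that add atoms: none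
Why: Heating triggers the [3,3]-sigmatropic Claisen rearrangement of the allyl enol ether (O–C7–C6=C5 with the enol carbon C4), which forms C4–C5 on the face that carried the C7 oxygen, breaks C7–O, moves the olefin to C6=C7 and turns the enol ether carbon into a second formyl group (trialdehyde 16); the closest precedent is the Claisen rearrangement of O-allyl enol ethers of 1,3-dicarbonyl compounds. SmI2 then closes ring A by ketyl (pinacol) coupling of the C2 aldehyde with one of the two formyl groups on C4, a six-membered closure of a 1,6-dialdehyde (6-exo attack of the ketyl on the second, samarium-bound carbonyl), as in known intramolecular SmI2 pinacol cyclisations. C5 is set by suprafacial chirality transfer from C7, so H5 should end up trans to C20 (trans ring fusion). C4 is set in the ring closure by the choice between the two diastereotopic formyl groups: the spectator formyl should take the axial position because an axial C18 methyl would be 1,3-diaxial to C20. C2 and C3 should be set cis by the samarium chelate, with both oxygens on the lower face, where the C2 oxygen is equatorial and clear of the axial C20 and C19 groups. The step needs chemoselective coupling of the unhindered C2 aldehyde with one neopentyl formyl group; the six-membered chelate, the limited amount of SmI2 and the low temperature should secure this while the third formyl group, the allylic sulfide and the ester stay untouched.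

Step 11
Reactants: 17 tert-butyl 2,3-dihydroxy-19-oxo-8-(phenylsulfanyl)labd-6-en-15-oate
Product: 18 tert-butyl 2,3-dihydroxy-19-oxolabd-7-en-15-oate
Conditions: Bu3SnH, AIBN (cat.), benzene, 80 °C
Reagents that add atoms: none
Why: Radical chain desulfurisation, in which homolysis of the tertiary allylic C–S bond gives the C6–C7–C8 allyl radical and hydrogen transfer to its less substituted terminus C6 should place the olefin in the trisubstituted C7=C8 position; a minor C6=C7 isomer is possible.

Step 12
Reactants: 18 tert-butyl 2,3-dihydroxy-19-oxolabd-7-en-15-oate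
Product: 19 tert-butyl 2-acetoxy-3-hydroxy-19-oxolabd-7-en-15-oate
Conditions: Ac2O (1.1 equiv), pyridine, CH2Cl2, 0 °C
Reagents that add atoms: acetic anhydride CC(=O)OC(C)=O
Why: Acylation should discriminate the equatorial C2 hydroxyl from the axial, neopentyl C3 hydroxyl next to the quaternary C4, with retention at C2.

Step 13
Reactants: 19 tert-butyl 2-acetoxy-3-hydroxy-19-oxolabd-7-en-15-oate
Product: 20 2-acetoxy-3-hydroxy-19-oxolabd-7-en-15-oic acid (target; configuration as in the given structure)
Conditions: CF3CO2H, CH2Cl2, 0 °C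
Reagents that add atoms: none
Why: Acidolysis of the tert-butyl ester (loss of isobutene) should leave the acetate, the non-enolisable β-hydroxy aldehyde and the trisubstituted olefin untouched at 0 °C.

**Compound list**

1 | (R)-citronellic acid | CC(C)=CCC[C@@H](C)CC(=O)O | starting material
2 | tert-butyl (3R)-3,7-dimethyloct-6-enoate | CC(C)=CCC[C@@H](C)CC(=O)OC(C)(C)C | intermediate
3 | tert-butyl (3R,6E)-8-hydroxy-3,7-dimethyloct-6-enoate (allylic alcohol, not isolated) | OC/C(C)=C/CC[C@@H](C)CC(=O)OC(C)(C)C | intermediate
4 | tert-butyl (3R,6E)-3,7-dimethyl-8-oxooct-6-enoate | O=C/C(C)=C/CC[C@@H](C)CC(=O)OC(C)(C)C | intermediate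
5 | (E)-1-(dimethylamino)-3-(tert-butyldimethylsilyloxy)buta-1,3-diene | CN(C)/C=C/C(=C)O[Si](C)(C)C(C)(C)C | starting material
6 | tert-butyl (3R)-5-[5-(tert-butyldimethylsilyloxy)-3-(dimethylamino)-2-formyl-2-methylcyclohex-4-en-1-yl]-3-methylpentanoate (cycloadduct, not isolated; endo adduct written, NMe2 and CHO on the lower face) | O=C[C@]1(C)[C@H](N(C)C)C=C(O[Si](C)(C)C(C)(C)C)C[C@H]1CC[C@@H](C)CC(=O)OC(C)(C)C | intermediate
7 | tert-butyl (3R)-5-(2-formyl-2-methyl-5-oxocyclohex-3-en-1-yl)-3-methylpentanoate (C20 and C9 side chain on the upper face) | O=C[C@]1(C)C=CC(=O)C[C@H]1CC[C@@H](C)CC(=O)OC(C)(C)C | intermediate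
8 | tert-butyl (3R)-5-[2-[(E)-2-methoxyethenyl]-2-methyl-5-oxocyclohex-3-en-1-yl]-3-methylpentanoate (enol ether, not isolated; E isomer written, both isomers converge) | CO/C=C/[C@]1(C)C=CC(=O)C[C@H]1CC[C@@H](C)CC(=O)OC(C)(C)C | intermediate
9 | tert-butyl (3R)-5-[2-(2,2-dimethoxyethyl)-2-methyl-5-oxocyclohex-3-en-1-yl]-3-methylpentanoate | COC(OC)C[C@]1(C)C=CC(=O)C[C@H]1CC[C@@H](C)CC(=O)OC(C)(C)C | intermediate
10 | tert-butyl (3R)-5-[2-(2,2-dimethoxyethyl)-2-methyl-5-oxo-6-(phenylsulfanyl)cyclohex-3-en-1-yl]-3-methylpentanoate (PhS on the lower face) | COC(OC)C[C@]1(C)C=CC(=O)[C@H](Sc2ccccc2)[C@H]1CC[C@@H](C)CC(=O)OC(C)(C)C | intermediate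
11 | tert-butyl (3R)-5-[2-(2,2-dimethoxyethyl)-2,6-dimethyl-5-oxo-6-(phenylsulfanyl)cyclohex-3-en-1-yl]-3-methylpentanoate (PhS upper face, C17 lower face) | COC(OC)C[C@]1(C)C=CC(=O)[C@@](C)(Sc2ccccc2)[C@H]1CC[C@@H](C)CC(=O)OC(C)(C)C | intermediate
12 | tert-butyl (3R)-5-[2-(2,2-dimethoxyethyl)-5-hydroxy-2,6-dimethyl-6-(phenylsulfanyl)cyclohex-3-en-1-yl]-3-methylpentanoate (C7 OH on the upper face) | COC(OC)C[C@]1(C)C=C[C@@H](O)[C@@](C)(Sc2ccccc2)[C@H]1CC[C@@H](C)CC(=O)OC(C)(C)C | intermediate
13 | tert-butyl (3R)-5-[5-hydroxy-2,6-dimethyl-2-(2-oxoethyl)-6-(phenylsulfanyl)cyclohex-3-en-1-yl]-3-methylpentanoate | O=CC[C@]1(C)C=C[C@@H](O)[C@@](C)(Sc2ccccc2)[C@H]1CC[C@@H](C)CC(=O)OC(C)(C)C | intermediate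
14 | (E)-3-ethoxy-2-methylprop-2-enal | CCO/C=C(\C)C=O | starting material
15 | tert-butyl (3R)-5-[2,6-dimethyl-5-[(E)-2-methyl-3-oxoprop-1-enoxy]-2-(2-oxoethyl)-6-(phenylsulfanyl)cyclohex-3-en-1-yl]-3-methylpentanoate | O=CC[C@]1(C)C=C[C@@H](O/C=C(\C)C=O)[C@@](C)(Sc2ccccc2)[C@H]1CC[C@@H](C)CC(=O)OC(C)(C)C | intermediate
16 | tert-butyl (3R)-5-[2,6-dimethyl-3-(2-methyl-1,3-dioxopropan-2-yl)-2-(2-oxoethyl)-6-(phenylsulfanyl)cyclohex-4-en-1-yl]-3-methylpentanoate (trialdehyde, not isolated; C4 on the upper face of C5) | O=CC[C@]1(C)[C@@H](C(C)(C=O)C=O)C=C[C@@](C)(Sc2ccccc2)[C@H]1CC[C@@H](C)CC(=O)OC(C)(C)C | intermediate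
17 | tert-butyl 2,3-dihydroxy-19-oxo-8-(phenylsulfanyl)labd-6-en-15-oate (2-OH, 3-OH, C18, H5, H9, C17 lower face; C19, C20, side chain, PhS upper face; 13R) | O[C@H]1C[C@@]2(C)[C@H](CC[C@@H](C)CC(=O)OC(C)(C)C)[C@](C)(Sc3ccccc3)C=C[C@@H]2[C@](C)(C=O)[C@H]1O | intermediate
18 | tert-butyl 2,3-dihydroxy-19-oxolabd-7-en-15-oate (ring configuration as in the target) | O[C@H]1C[C@@]2(C)[C@H](CC[C@@H](C)CC(=O)OC(C)(C)C)C(C)=CC[C@@H]2[C@](C)(C=O)[C@H]1O | intermediate
19 | tert-butyl 2-acetoxy-3-hydroxy-19-oxolabd-7-en-15-oate | CC(=O)O[C@H]1C[C@@]2(C)[C@H](CC[C@@H](C)CC(=O)OC(C)(C)C)C(C)=CC[C@@H]2[C@](C)(C=O)[C@H]1O | intermediate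
20 | 2-acetoxy-3-hydroxy-19-oxolabd-7-en-15-oic acid (CNP0180877.1) | CC(=O)O[C@H]1C[C@@]2(C)[C@H](CC[C@@H](C)CC(=O)O)C(C)=CC[C@@H]2[C@](C)(C=O)[C@H]1O | target

**Count and risks**

Total step count: 13. Longest linear sequence: 13 steps (1 → 20); compounds 5 and 14 are bought.

Steps most likely to fail:

Step 10 (key step). The hindered allylic enol ether may ionise or eliminate at 160 °C before the sigmatropic shift, and the reductive stage may lose chemoselectivity (coupling within the geminal dialdehyde or over-reduction of the third formyl group). Fallback: the C4–C5 bond is made at room temperature by an ionic, metal-catalysed route. Compound 15 is treated with Pd(PPh3)4 (zerovalent palladium) in THF. Ionisation of the allylic C7–O bond and C-attack of the 2-methylmalonaldehyde enolate on the allyl complex proceed with double inversion, so C4 arrives on the same face as in the Claisen shift; attack at C7 instead of C5 is the regiochemical risk of this route. This gives trialdehyde 16, at which point the route is rejoined: 16 is coupled with SmI2 at −78 °C as in the second stage of step 10. No new compound is made.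

Step 3. The trisubstituted enal may be too unreactive under hydrogen-bond catalysis, or the facial selectivity may be poor, which would give inseparable C9/C10 diastereomers. Fallback: stronger Lewis-acid activation with a different diene. Compound 4 reacts with 2-(triisopropylsilyloxy)buta-1,3-diene in the presence of a chiral oxazaborolidinium triflimide (CH2Cl2, −78 → −20 °C) to give the silyl enol ether cycloadduct F1. Saegusa oxidation of F1 (Pd(OAc)2, MeCN, rt) introduces the C5=C6 double bond and returns the route to compound 7.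

Step 9. The hindered C7 hydroxyl (next to the quaternary C8) may exchange slowly, and the acid may ionise the allylic alcohol or condense the free aldehyde. Fallback: the enol ether is built under basic conditions before the aldehyde is unmasked. Compound 12 is deprotonated with KN(SiMe3)2 (THF, −78 °C) and the alkoxide adds to excess 14 with loss of ethoxide (addition–elimination) to give the acetal-protected allyl enol ether F2. Water-free acetal exchange of F2 (acetone, pyridinium p-toluenesulfonate, rt) then frees the C2 aldehyde and returns the route to compound 15.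

Further compounds
F1 | step 3 | tert-butyl (3R)-5-[2-formyl-2-methyl-5-(triisopropylsilyloxy)cyclohex-4-en-1-yl]-3-methylpentanoate | O=C[C@]1(C)CC=C(O[Si](C(C)C)(C(C)C)C(C)C)C[C@H]1CC[C@@H](C)CC(=O)OC(C)(C)C
F2 | step 9 | tert-butyl (3R)-5-[2-(2,2-dimethoxyethyl)-2,6-dimethyl-5-[(E)-2-methyl-3-oxoprop-1-enoxy]-6-(phenylsulfanyl)cyclohex-3-en-1-yl]-3-methylpentanoate | COC(OC)C[C@]1(C)C=C[C@@H](O/C=C(\C)C=O)[C@@](C)(Sc2ccccc2)[C@H]1CC[C@@H](C)CC(=O)OC(C)(C)C
F0 | step 10 | none | none
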